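Its constants belong to no real substance, and the outcome is calculated.

How far does this flask get in 2.0 h, and what do I change for the next run: the solid base, or the concentration of electrophile?

electrophile 0.20 M; protonated nucleophile 1.00 equiv; solid base 1.20 equiv; time 2.0 h

    crystals ⇌ acid set free, rate k1*(cs1 - [acid set free]) while solid is left; crystals form when [acid set free] > cs1 (cs1 = 7.5 mM, k1 = 0.022 s⁻¹)
    solid base ⇌ free base, rate k2*(cs2 - [free base]) while solid is left; crystals form when [free base] > cs2 (cs2 = 14 mM, k2 = 1.9 × 10⁻⁴ s⁻¹)
    nucleophile + acid set free ⇌ protonated nucleophile, settled at all times (K3 = 680 M⁻¹)
    electrophile + nucleophile → acid set free + target (k4 = 0.033 M⁻¹ s⁻¹)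
    acid set free + free base ⇌ salt of the base (K5 = 3800 M⁻¹, k5 = 0.013 M⁻¹ s⁻¹)

1. part of the electrophile that has reacted at 2.0 h
2. share of the unused nucleophile that is free and not bound as protonated nucleophile, at 2.0 h

- what is said of acid set free includes crystals
- crystals, solid base is a solid; its amount is given per volume of the solution
- at the start none of the solid base is in solution
- run time (flask): 2.0 h

The protonated nucleophile, dissociating by itself, gives about 17.1 mM of acid set free, above the solubility of 7.5 mM, so crystals form. With nothing feeding it, acid set free would fall back toward solubility with a half-life of 31.5 s, much shorter than the run. But the coupling keeps releasing acid set free, so it stands above solubility while the coupling runs. As a first reckoning I still take it at solubility, knowing that this puts the free share, and with it my conversion, on the high side.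

The ratio of protonated to free nucleophile is then 5.10, ten to the power 0.708. The free share is f = 16.4%, and protonated nucleophile is the resting state.

Electrophile and nucleophile pool start equal and fall together, so the coupling runs second order with the constant reduced by f. Here 7.79 is the product of f, the coupling constant, the electrophile charge and the time; I name it the reach D, the ratio of reacted to unreacted electrophile at equal charges. It is ten to the power 0.892, which means 88.6% reacted.

Diluting to 0.12 M takes 0.222 off that exponent. Solid base has no place in D, and it can deliver at most 0.0192 M in the run, less than the 0.20 M of electrophile. So I leave the solid base and keep the concentration.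

The forecast says 86.5% and 15.9%, both lower than my figures, and it notes: “Supersaturation is therefore significant early on”.

The simulation gives 86.7% and 15.9%. In this flask acid set free stands at 0.0134 M at 0.200 h, 1.79 times its solubility, and half of the coupling's turnover is done by 0.336 h. It has come down to 0.00778 M at 2.00 h, and reacted to unreacted is 6.52 against D of 7.79. In the neighbour at 0.12 M, the reach falls to 4.67, which means 82.4% reacted, and that flask gives 80.7%.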